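**Plan**

1. Retrosynthesis: the two angelate acyl–O bonds and the two late oxiranes (C4–C5, C10–C11) are removed first. The C8 carbinol beside the exocyclic C7=C14 methylene is the zinc-opened form of a C7–C8 oxirane carrying a C14 iodomethyl group. That oxirane is the epoxide of an (E)-C7=C8 allylic alcohol whose CH2OH is C14, and this 2,3-epoxy-alcohol retron makes the key step possible.
2. The allylic alcohol is cut at C14–O/C8–S ([2,3] shift of an allyl sulfoxide) and at C8–C9 (prenyl bromide). The sulfoxide comes from the isopropenyl group of (R)-carvone, and the ring oxygens from α′-hydroxylation (C2) and carbonyl reduction (C3).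
3. Forward: ring oxygenation on carvone, allylic chloride, sulfoxide, C8–C9 alkylation, [2,3] shift, C7–C8 oxirane (key step, first new ring), reductive opening, both angelates, C4–C5 oxirane, C10–C11 oxirane.
4. Stereochemistry: C1 from carvone; C2 by anti hydroxylation then Mitsunobu inversion; C3 by Luche reduction anti to the C2 silyloxy group; C8 by the L-(+)-tartrate titanium catalyst (C7 is erased later); C4/C5 by the C2 hydroxyl (vanadium); C10 by the D-fructose-derived ketone.
5. Numbering in all names: ring C1 (side chain), C2 (OH), C3 (angelate), C4 (methyl), C5, C6; chain C7 (=C14H2), C8 (angelate), C9, C10, C11.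

Key step: step 11

Remark on the chemistry: the Rubottom step is taken to deliver the C2 oxygen trans to the isopropenyl group (attack anti to the C1 substituent), so an inversion follows; sulfoxides 12 and 14 are carried as epimer mixtures at sulfur (and C8 in 14), centres that vanish in step 10.

**Route**

Step 1
Reactants: 1 (R)-carvone
Product: 4 trans-6-hydroxycarvone, via silyl dienol ether 2 (not isolated), via trans silyloxy ketone 3 (not isolated)
Conditions: LiN(iPr)2, THF, −78 °C; Me3SiCl; then mCPBA, CH2Cl2, −20 °C; then 1 M HCl, THF, 0 °C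
Reagents that add atoms: mCPBA (3-chloroperoxybenzoic acid), OOC(=O)c1cccc(Cl)c1
Why: Rubottom oxidation, in which kinetic α′-deprotonation gives the cross-conjugated silyl dienol ether, the peracid epoxidises its electron-rich enol double bond from the face opposite the C1 isopropenyl group, and silyl migration with acid hydrolysis should leave the C2 hydroxyl trans to the side chain.

Step 2
Reactants: 4 trans-6-hydroxycarvone
Product: 6 cis-6-hydroxycarvone, via cis 4-nitrobenzoate 5 (not isolated)
Conditions: PPh3, DIAD, 4-O2NC6H4CO2H, THF, 0 °C → rt; then K2CO3 (0.2 equiv), MeOH, 0 °C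
Reagents that add atoms: 4-nitrobenzoic acid, OC(=O)c1ccc(cc1)[N+](=O)[O-]
Why: Mitsunobu inversion under the 4-nitrobenzoic acid protocol used for hindered equatorial cyclohexanols, in which carboxylate displaces the C2 oxyphosphonium group in an SN2 step helped by the adjacent carbonyl so that C2–O ends cis to the side chain, and brief methanolysis of the activated ester should free the alcohol before the α-centre can epimerise.

Step 3
Reactants: 6 cis-6-hydroxycarvone
Product: 7 cis-6-(tert-butyldimethylsilyloxy)carvone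
Conditions: TBSOTf, 2,6-lutidine, CH2Cl2, −78 °C
Reagents that add atoms: tert-butyldimethylsilyl triflate, CC(C)(C)[Si](C)(C)OS(=O)(=O)C(F)(F)F
Why: Silyl ether formation with the triflate at low temperature should cap the hindered axial α-ketol hydroxyl under conditions too mild to epimerise C2.

Step 4
Reactants: 7 cis-6-(tert-butyldimethylsilyloxy)carvone
Product: 8 allylic chloride (2-(chloromethyl)vinyl group on C1)
Conditions: Ca(OCl)2, CO2 (solid), CH2Cl2/H2O, 0 °C
Reagents that add atoms: calcium hypochlorite, [Ca+2].[O-]Cl.[O-]Cl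
Why: Ene-type allylic chlorination by HOCl formed in the flask should attack only the electron-rich 1,1-disubstituted isopropenyl alkene, the ring alkene being deactivated as an enone, and makes the chloromethyl carbon (future C8) and the methylene (future C14).

Step 5
Reactants: 8 allylic chloride
Product: 9 C3 allylic alcohol (2-O-TBS)
Conditions: NaBH4, CeCl3·7H2O, MeOH, −78 °C
Reagents that add atoms: none
Why: Luche reduction, in which the cerium-modified borohydride adds 1,2 to the enone from the α face, anti to the axial C2 silyloxy group and the C1 substituent, so the C3 hydroxyl should be set cis to both (3S).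

Step 6
Reactants: 9 C3 allylic alcohol
Product: 10 C3 triethylsilyl ether
Conditions: Et3SiCl, imidazole, DMF, 0 °C
Reagents that add atoms: chlorotriethylsilane, CC[Si](Cl)(CC)CC
Why: Standard silylation gives a C3 ether more labile than the C2 tert-butyldimethylsilyl ether, which allows the two oxygens to be told apart later.

Step 7
Reactants: 10 C3 triethylsilyl ether
Product: 11 allyl phenyl sulfide
Conditions: PhSNa, THF/DMF, 0 °C
Reagents that add atoms: sodium benzenethiolate, [Na+].[S-]c1ccccc1
Why: SN2 displacement of the primary allylic chloride by thiolate should be clean now that the enone, a competing conjugate acceptor, has been reduced.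

Step 8
Reactants: 11 allyl phenyl sulfide
Product: 12 allyl phenyl sulfoxide (both sulfur epimers)
Conditions: mCPBA (1.0 equiv), CH2Cl2, −78 °C
Reagents that add atoms: mCPBA (3-chloroperoxybenzoic acid), OOC(=O)c1cccc(Cl)c1
Why: Sulfide-to-sulfoxide oxidation with one equivalent of peracid at low temperature is much faster than epoxidation of any of the alkenes.

Step 9
Reactants: 12 allyl phenyl sulfoxide; 13 prenyl bromide
Product: 14 C8-prenylated allyl sulfoxide (mixture at C8 and sulfur)
Conditions: LiN(iPr)2, THF, −78 °C; then 13, −78 → −40 °C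
Reagents that add atoms: none
Why: α-Alkylation of a lithiated allylic sulfoxide, in which deprotonation at C8 (allylic and α to sulfur) and SN2 attack on the primary carbon of prenyl bromide should form the C8–C9 bond, such anions alkylating at the α-carbon.

Step 10
Reactants: 14 C8-prenylated allyl sulfoxide
Product: 16 (E)-allylic alcohol (C14 hydroxymethyl on C7=C8; 2-O-TBS; 3-O-TES), via allyl sulfenate 15 (not isolated)
Conditions: Et2NH, MeOH, 40 °C
Reagents that add atoms: none
Why: Mislow–Evans [2,3]-sigmatropic rearrangement, in which the sulfoxide oxygen bonds to C14 as C8–S breaks, the C9 chain sits pseudo-equatorial in the envelope transition state so that the new C7=C8 bond should be E, and the amine traps the sulfenate as the alcohol.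

Step 11
Reactants: 16 (E)-allylic alcohol
Product: 17 (7S,8S)-7,8-epoxy alcohol
Conditions: Ti(OiPr)4 (0.2 equiv), L-(+)-diethyl tartrate (0.24 equiv), t-BuOOH, 4 Å molecular sieves, CH2Cl2, −20 °C
Reagents that add atoms: tert-butyl hydroperoxide, CC(C)(C)OO
Why: Katsuki–Sharpless asymmetric epoxidation: the C14 hydroxyl and the hydroperoxide bind to the titanium tartrate dimer, and the distal peroxide oxygen is passed to C7=C8 in a concerted syn transfer. The oxirane (O, C7, C8) closes in this single [2+1] event by forming C7–O and C8–O together, so the E geometry is kept and CH2OH and C9 end trans on the ring. Both new centres are set by the L-(+)-tartrate ligand, which with (E)-2-substituted alk-2-en-1-ols gives the (2S,3S)-type epoxy alcohol, here 7S,8S; C8–O then has the configuration of the target and C7 is erased in step 13. The step needs reagent control over the bias of the neighbouring C1 stereocentre and chemoselectivity against the C4=C5 and C10=C11 alkenes. Both should hold because ligand-accelerated oxygen transfer reaches only an alkene held by a titanium-bound allylic alkoxide, and the only free hydroxyl is the primary one at C14. The closest known reaction type is the epoxidation of (E)-2-alkylalk-2-en-1-ols, among the best substrates of this reaction.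

Step 12
Reactants: 17 (7S,8S)-7,8-epoxy alcohol
Product: 18 C14 epoxy iodide
Conditions: PPh3, I2, imidazole, THF, 0 °C
Reagents that add atoms: iodine, II
Why: Appel-type iodination of the primary alcohol under imidazole buffering should leave the oxirane and both silyl ethers intact.

Step 13
Reactants: 18 C14 epoxy iodide
Product: 20 C3,C8-diol (2-O-TBS; C7=C14 methylene), via C3-silylated allylic alcohol 19 (not isolated)
Conditions: Zn dust, AcOH/THF/H2O (3:1:1), 0 °C → rt
Reagents that add atoms: none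
Why: Reductive opening of a 2,3-epoxy iodide, in which zinc inserts into C14–I and β-elimination breaks C7–O to give the C7=C14 methylene and the C8 alcohol with C8–O untouched (1,3-transposition), after which the aqueous acetic acid should hydrolyse the triethylsilyl ether and spare the hindered tert-butyldimethylsilyl ether.

Step 14
Reactants: 20 C3,C8-diol
Product: 21 C3,C8-bis-angelate (2-O-TBS)
Conditions: angelic acid, 2,4,6-Cl3C6H2COCl, Et3N, toluene, rt; then 20, 80 °C
Reagents that add atoms: angelic acid ((Z)-2-methylbut-2-enoic acid), C/C=C(/C)C(=O)O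
Why: Yamaguchi-type esterification with the preformed mixed anhydride and no nucleophilic catalyst should acylate both hindered allylic alcohols without Z-to-E isomerisation to the tiglate.

Step 15
Reactants: 21 C3,C8-bis-angelate (2-O-TBS)
Product: 22 C2 alcohol bis-angelate
Conditions: HF·pyridine, pyridine, THF, 0 °C → rt
Reagents that add atoms: none
Why: Fluoride desilylation under buffered acidic conditions, chosen because no epoxide is present yet and because basic fluoride would favour migration of the C3 acyl group to the cis C2 hydroxyl.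

Step 16
Reactants: 22 C2 alcohol bis-angelate
Product: 23 4,5-epoxide
Conditions: VO(acac)2 (5 mol %), t-BuOOH, CH2Cl2, 0 °C → rt
Reagents that add atoms: tert-butyl hydroperoxide, CC(C)(C)OO
Why: Hydroxyl-directed vanadium-catalysed epoxidation, in which the axial homoallylic C2 vanadate delivers oxygen to the same face of the trisubstituted C4=C5 bond and should set 4S,5S cis to the C2 and C3 oxygens, while the undirected C10=C11 bond and the 1,1-disubstituted, ester-deactivated C7=C14 bond should be left.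

Step 17
Reactants: 23 4,5-epoxide
Product: 24 CNP0296086.3
Conditions: D-fructose-derived ketone catalyst (1,2:4,5-di-O-isopropylidene-β-D-erythro-2,3-hexodiulo-2,6-pyranose, 30 mol %), KHSO5 (as 2KHSO5·KHSO4·K2SO4), K2CO3, Bu4NHSO4, MeCN/(MeO)2CH2/aq. Na2B4O7 buffer, 0 °C
Reagents that add atoms: potassium peroxymonosulfate, [K+].[O-]S(=O)(=O)OO
Why: Shi epoxidation, in which the chiral dioxirane epoxidises the most electron-rich trisubstituted alkene (C10=C11) through the spiro transition state that should give the 10R oxirane, the conjugated angelate alkenes and the deactivated C7=C14 bond reacting far more slowly.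

**Compound list**

1 | (R)-carvone, (5R)-2-methyl-5-(prop-1-en-2-yl)cyclohex-2-en-1-one | CC1=CC[C@H](CC1=O)C(C)=C | starting material
2 | trimethyl{[(3R)-6-methyl-3-(prop-1-en-2-yl)cyclohexa-1,5-dien-1-yl]oxy}silane | C=C(C)[C@@H]1CC=C(C)C(O[Si](C)(C)C)=C1 | intermediate
3 | (5S,6S)-2-methyl-5-(prop-1-en-2-yl)-6-[(trimethylsilyl)oxy]cyclohex-2-en-1-one | C=C(C)[C@@H]1CC=C(C)C(=O)[C@H]1O[Si](C)(C)C | intermediate
4 | trans-6-hydroxycarvone, (5S,6S)-6-hydroxy-2-methyl-5-(prop-1-en-2-yl)cyclohex-2-en-1-one | C=C(C)[C@@H]1CC=C(C)C(=O)[C@H]1O | intermediate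
5 | (1R,6S)-3-methyl-2-oxo-6-(prop-1-en-2-yl)cyclohex-3-en-1-yl 4-nitrobenzoate | C=C(C)[C@@H]1CC=C(C)C(=O)[C@@H]1OC(=O)c2ccc(cc2)[N+](=O)[O-] | intermediate
6 | cis-6-hydroxycarvone, (5S,6R)-6-hydroxy-2-methyl-5-(prop-1-en-2-yl)cyclohex-2-en-1-one | C=C(C)[C@@H]1CC=C(C)C(=O)[C@@H]1O | intermediate
7 | (5S,6R)-6-[(tert-butyldimethylsilyl)oxy]-2-methyl-5-(prop-1-en-2-yl)cyclohex-2-en-1-one | C=C(C)[C@@H]1CC=C(C)C(=O)[C@@H]1O[Si](C)(C)C(C)(C)C | intermediate
8 | (5S,6R)-6-[(tert-butyldimethylsilyl)oxy]-5-(3-chloroprop-1-en-2-yl)-2-methylcyclohex-2-en-1-one | ClCC(=C)[C@@H]1CC=C(C)C(=O)[C@@H]1O[Si](C)(C)C(C)(C)C | intermediate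
9 | (1S,5S,6R)-6-[(tert-butyldimethylsilyl)oxy]-5-(3-chloroprop-1-en-2-yl)-2-methylcyclohex-2-en-1-ol | ClCC(=C)[C@@H]1CC=C(C)[C@H](O)[C@@H]1O[Si](C)(C)C(C)(C)C | intermediate
10 | tert-butyl{[(1R,2S,6S)-6-(3-chloroprop-1-en-2-yl)-3-methyl-2-[(triethylsilyl)oxy]cyclohex-3-en-1-yl]oxy}dimethylsilane | ClCC(=C)[C@@H]1CC=C(C)[C@H](O[Si](CC)(CC)CC)[C@@H]1O[Si](C)(C)C(C)(C)C | intermediate
11 | tert-butyldimethyl{[(1R,2S,6S)-3-methyl-6-[3-(phenylsulfanyl)prop-1-en-2-yl]-2-[(triethylsilyl)oxy]cyclohex-3-en-1-yl]oxy}silane | C=C(CSc2ccccc2)[C@@H]1CC=C(C)[C@H](O[Si](CC)(CC)CC)[C@@H]1O[Si](C)(C)C(C)(C)C | intermediate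
12 | tert-butyldimethyl{[(1R,2S,6S)-3-methyl-6-[3-(phenylsulfinyl)prop-1-en-2-yl]-2-[(triethylsilyl)oxy]cyclohex-3-en-1-yl]oxy}silane (both sulfur epimers) | C=C(CS(=O)c2ccccc2)[C@@H]1CC=C(C)[C@H](O[Si](CC)(CC)CC)[C@@H]1O[Si](C)(C)C(C)(C)C | intermediate
13 | prenyl bromide, 1-bromo-3-methylbut-2-ene | CC(C)=CCBr | starting material
14 | tert-butyldimethyl{[(1R,2S,6S)-3-methyl-6-[6-methyl-3-(phenylsulfinyl)hepta-1,5-dien-2-yl]-2-[(triethylsilyl)oxy]cyclohex-3-en-1-yl]oxy}silane (mixture at C8 and sulfur) | C=C(C(CC=C(C)C)S(=O)c2ccccc2)[C@@H]1CC=C(C)[C@H](O[Si](CC)(CC)CC)[C@@H]1O[Si](C)(C)C(C)(C)C | intermediate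
15 | (2E)-2-[(1S,5S,6R)-6-[(tert-butyldimethylsilyl)oxy]-4-methyl-5-[(triethylsilyl)oxy]cyclohex-3-en-1-yl]-6-methylhepta-2,5-dien-1-yl benzenesulfenate | c2ccccc2SOC/C(=C/CC=C(C)C)[C@@H]1CC=C(C)[C@H](O[Si](CC)(CC)CC)[C@@H]1O[Si](C)(C)C(C)(C)C | intermediate
16 | (2E)-2-[(1S,5S,6R)-6-[(tert-butyldimethylsilyl)oxy]-4-methyl-5-[(triethylsilyl)oxy]cyclohex-3-en-1-yl]-6-methylhepta-2,5-dien-1-ol | OC/C(=C/CC=C(C)C)[C@@H]1CC=C(C)[C@H](O[Si](CC)(CC)CC)[C@@H]1O[Si](C)(C)C(C)(C)C | intermediate
17 | {(2S,3S)-2-[(1R,5S,6R)-6-[(tert-butyldimethylsilyl)oxy]-4-methyl-5-[(triethylsilyl)oxy]cyclohex-3-en-1-yl]-3-(3-methylbut-2-en-1-yl)oxiran-2-yl}methanol | OC[C@@]1(O[C@H]1CC=C(C)C)[C@@H]2CC=C(C)[C@H](O[Si](CC)(CC)CC)[C@@H]2O[Si](C)(C)C(C)(C)C | intermediate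
18 | tert-butyl{[(1R,2S,6R)-6-[(2R,3S)-2-(iodomethyl)-3-(3-methylbut-2-en-1-yl)oxiran-2-yl]-3-methyl-2-[(triethylsilyl)oxy]cyclohex-3-en-1-yl]oxy}dimethylsilane | IC[C@@]1(O[C@H]1CC=C(C)C)[C@@H]2CC=C(C)[C@H](O[Si](CC)(CC)CC)[C@@H]2O[Si](C)(C)C(C)(C)C | intermediate
19 | (3S)-2-[(1S,5S,6R)-6-[(tert-butyldimethylsilyl)oxy]-4-methyl-5-[(triethylsilyl)oxy]cyclohex-3-en-1-yl]-6-methylhepta-1,5-dien-3-ol | C=C([C@@H](O)CC=C(C)C)[C@@H]1CC=C(C)[C@H](O[Si](CC)(CC)CC)[C@@H]1O[Si](C)(C)C(C)(C)C | intermediate
20 | (1S,5S,6R)-6-[(tert-butyldimethylsilyl)oxy]-5-[(3S)-3-hydroxy-6-methylhepta-1,5-dien-2-yl]-2-methylcyclohex-2-en-1-ol | C=C([C@@H](O)CC=C(C)C)[C@@H]1CC=C(C)[C@H](O)[C@@H]1O[Si](C)(C)C(C)(C)C | intermediate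
21 | (1S,5S,6R)-6-[(tert-butyldimethylsilyl)oxy]-2-methyl-5-[(3S)-6-methyl-3-{[(2Z)-2-methylbut-2-enoyl]oxy}hepta-1,5-dien-2-yl]cyclohex-2-en-1-yl (2Z)-2-methylbut-2-enoate | C=C([C@H](CC=C(C)C)OC(=O)/C(C)=C\C)[C@@H]1CC=C(C)[C@H](OC(=O)/C(C)=C\C)[C@@H]1O[Si](C)(C)C(C)(C)C | intermediate
22 | (1S,5S,6R)-6-hydroxy-2-methyl-5-[(3S)-6-methyl-3-{[(2Z)-2-methylbut-2-enoyl]oxy}hepta-1,5-dien-2-yl]cyclohex-2-en-1-yl (2Z)-2-methylbut-2-enoate | C=C([C@H](CC=C(C)C)OC(=O)/C(C)=C\C)[C@@H]1CC=C(C)[C@H](OC(=O)/C(C)=C\C)[C@@H]1O | intermediate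
23 | (1S,2R,3R,4S,5S,8S)-3,8-bis(angeloyloxy)-4,5-epoxybisabola-7(14),10-dien-2-ol | C=C([C@H](CC=C(C)C)OC(=O)/C(C)=C\C)[C@@H]1C[C@@H]2O[C@]2(C)[C@H](OC(=O)/C(C)=C\C)[C@@H]1O | intermediate
24 | CNP0296086.3, (1S,2R,3R,4S,5S,8S,10R)-3,8-bis(angeloyloxy)-4,5:10,11-diepoxybisabol-7(14)-en-2-ol | C=C([C@H](C[C@H]1OC1(C)C)OC(=O)/C(C)=C\C)[C@@H]1C[C@@H]2O[C@]2(C)[C@H](OC(=O)/C(C)=C\C)[C@@H]1O | target

**Step count and risks**

Total steps: 17. Longest linear sequence: 17 steps from (R)-carvone; prenyl bromide and angelic acid enter as commercial reagents.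

Steps most likely to fail:

Step 2. The SN2 displacement at C2 may be slow because the nucleophile must approach cis to the C1 substituent. Enolisation of the activated α-ketol could then compete, or the cis α-ketol could epimerise during methanolysis. The fallback sets out from 4 and comes back at 7. Compound 4 would be silylated (TBSOTf, 2,6-lutidine) to the trans silyl ether F1. F1 would be deprotonated at C2 with LiN(iPr)2 in THF at −78 °C, and the enolate protonated kinetically with 2,6-di-tert-butylphenol from the face opposite the C1 substituent. This contra-thermodynamic epimerisation replaces the substitution and should give 7 directly.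

Step 10. The [2,3] shift may lose E selectivity, because in the E transition state the C9 chain must lie cis to the bulky ring substituent on C7. The fallback sets out from 14 and comes back at 20, and it uses the fact that C7 is erased later. If the rearrangement gives the Z alkene, it would lead through the Z sulfenate F2 to the Z allylic alcohol F3. F3 would be epoxidised with Ti(OiPr)4, D-(−)-diethyl tartrate and t-BuOOH. With the Z alkene the antipodal ligand places oxygen on the same face of C8 as in 17, giving the C7-epimeric cis-epoxy alcohol F4. Iodination (PPh3, I2, imidazole) would give F5, and Zn in AcOH/THF/H2O would converge through 19 on 20. An E/Z mixture could be separated and each isomer taken on with its own tartrate.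

Step 14. Acylation of the hindered C3 hydroxyl may stall, or the forcing conditions may isomerise the angelate to the tiglate. The fallback sets out from 20 and comes back at 21, and it builds the Z alkene after the ester bond. Both hydroxyls would be esterified with 2-(diphenoxyphosphoryl)propanoic acid (DCC, DMAP, CH2Cl2), which has no alkene to isomerise, giving the bis-phosphonate F6. A Z-selective Horner–Wadsworth–Emmons reaction of the diaryl phosphonate with acetaldehyde (NaH, THF, −78 °C) would then form both (Z)-2-methylbut-2-enoates in place and give 21.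

Further compounds
F1 | step 2 | (5S,6S)-6-[(tert-butyldimethylsilyl)oxy]-2-methyl-5-(prop-1-en-2-yl)cyclohex-2-en-1-one | C=C(C)[C@@H]1CC=C(C)C(=O)[C@H]1O[Si](C)(C)C(C)(C)C
F2 | step 10 | (2Z)-2-[(1S,5S,6R)-6-[(tert-butyldimethylsilyl)oxy]-4-methyl-5-[(triethylsilyl)oxy]cyclohex-3-en-1-yl]-6-methylhepta-2,5-dien-1-yl benzenesulfenate | c2ccccc2SOC/C(=C\CC=C(C)C)[C@@H]1CC=C(C)[C@H](O[Si](CC)(CC)CC)[C@@H]1O[Si](C)(C)C(C)(C)C
F3 | step 10 | (2Z)-2-[(1S,5S,6R)-6-[(tert-butyldimethylsilyl)oxy]-4-methyl-5-[(triethylsilyl)oxy]cyclohex-3-en-1-yl]-6-methylhepta-2,5-dien-1-ol | OC/C(=C\CC=C(C)C)[C@@H]1CC=C(C)[C@H](O[Si](CC)(CC)CC)[C@@H]1O[Si](C)(C)C(C)(C)C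
F4 | step 10 | C7 epimer of 17, (2R,3S)-configured cis-epoxy alcohol | OC[C@]1(O[C@H]1CC=C(C)C)[C@@H]2CC=C(C)[C@H](O[Si](CC)(CC)CC)[C@@H]2O[Si](C)(C)C(C)(C)C
F5 | step 10 | C7 epimer of 18, cis-epoxy iodide | IC[C@]1(O[C@H]1CC=C(C)C)[C@@H]2CC=C(C)[C@H](O[Si](CC)(CC)CC)[C@@H]2O[Si](C)(C)C(C)(C)C
F6 | step 14 | (1S,5S,6R)-6-[(tert-butyldimethylsilyl)oxy]-5-[(3S)-3-{[2-(diphenoxyphosphoryl)propanoyl]oxy}-6-methylhepta-1,5-dien-2-yl]-2-methylcyclohex-2-en-1-yl 2-(diphenoxyphosphoryl)propanoate (epimers at the phosphonate α-carbons) | C=C([C@H](CC=C(C)C)OC(=O)C(C)P(=O)(Oc2ccccc2)Oc3ccccc3)[C@@H]1CC=C(C)[C@H](OC(=O)C(C)P(=O)(Oc4ccccc4)Oc5ccccc5)[C@@H]1O[Si](C)(C)C(C)(C)C
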